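**Plan**

- The target is a furan-2(5H)-one (ring O1, C2 carbonyl, C3, C4, C5; exocyclic C6; side-chain carbinol C1'). C3 carries the C2 carboxyl carbon and the C1' carbinol, and C4 carries Br. This is the α-(1-hydroxyalkyl)-β-bromoacrylate array of a bromo-aldol (β-halo Morita–Baylis–Hillman) adduct, which is what permits a three-component assembly.
- Retrosynthesis: C6–I and the C5=C6 alkene go back to a C5 methyl lactol. The lactone ring opens to a keto ester masked as a dioxolane. C3–C1' and C4–Br are then cut together to butanal, Me3SiBr and a ketal ynoate. C2–C3 is cut last to a lithium acetylide and methyl chloroformate.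
- Forward: C2–C3 first, then C4–Br and C3–C1' in one operation, then the only ring (the lactone, O1 between C2 and C5) closes on acid hydrolysis, then the exocyclic alkene and the iodine are installed.
- Stereochemistry: C1' (R) is set by a chiral oxazaborolidinium in the bromo-aldol and is never touched at carbon afterwards. The cis ester/ketal geometry comes from the side of the allenolate taken by the aldehyde. The Z iodoalkene comes from elimination with iodine turned away from the C4 bromine.

Key step: step 3

Assumption: the (S)-configured oxazaborolidinium is taken to shield the re face of bound butanal, as in its other aldehyde additions, so that si-face attack gives R; if the sense is the reverse, the (R)-catalyst is used with no other change.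

**Step 1**
Reactants: 1 but-3-yn-2-one
Product: 2 2-ethynyl-2-methyl-1,3-dioxolane
Conditions: (Me3SiOCH2)2, Me3SiOSO2CF3 (2 mol%), CH2Cl2, −78 °C; pyridine quench
Reagents that add atoms: 1,2-bis(trimethylsilyloxy)ethane, C[Si](C)(C)OCCO[Si](C)(C)C
Why: Noyori ketalisation, in which the silyl-activated carbonyl is trapped by the bis-silyl glycol at low temperature and driven by formation of hexamethyldisiloxane, avoids the conjugate addition of free glycol that plagues ynones under protic acid.

**Step 2**
Reactants: 2 2-ethynyl-2-methyl-1,3-dioxolane; 3 methyl chloroformate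
Product: 5 methyl 3-(2-methyl-1,3-dioxolan-2-yl)prop-2-ynoate, via lithium acetylide 4 (not isolated)
Conditions: n-BuLi, THF, −78 °C; then ClCO2Me, −78 → 0 °C
Reagents that add atoms: none
Why: Deprotonation of the terminal alkyne and C-acylation of the lithium acetylide with a chloroformate is the standard route to ynoates, and the dioxolane is inert to the base.

**Step 3**
Reactants: 5 methyl 3-(2-methyl-1,3-dioxolan-2-yl)prop-2-ynoate; 6 butanal; 7 bromotrimethylsilane
Product: 9 methyl (E)-3-bromo-3-(2-methyl-1,3-dioxolan-2-yl)-2-[(R)-1-(trimethylsilyloxy)butyl]prop-2-enoate, via silyl allenolate 8 (not isolated)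
Conditions: 5 (1.3 equiv), Me3SiBr (1.4 equiv), EtCN, −40 °C; then butanal (1.0 equiv), (S)-3,3-diphenyl-1-(2-methylphenyl)tetrahydro-1H,3H-pyrrolo[1,2-c][1,3,2]oxazaborole·HN(SO2CF3)2 (20 mol%), −78 °C; Et3N, then pH 7 phosphate buffer
Reagents that add atoms: none
Why: Proposed new method: Me3SiBr silylates the ester carbonyl of 5 while bromide adds to the β-alkyne carbon to give the silyl allenyl ketene acetal 8, whose central (α) carbon attacks butanal bound to the cationic oxazaborolidinium in an open Mukaiyama-type transition state, with silyl transfer to the new alkoxide releasing the catalyst; the closest known reaction type is the oxazaborolidinium-catalysed three-component iodo-aldol of propiolates, Me3SiI and aldehydes that gives β-iodo Morita–Baylis–Hillman esters. The extension lies in bromide as the halide and in an internal ynoate whose β-carbon bears a fully substituted ketal carbon. No ring is closed; one C–C bond (C3–C1') and one C–Br bond (C4–Br) are formed. The C1' stereocentre is controlled by the catalyst: butanal is held by B–O coordination and a formyl C–H···O contact so that its re face is covered by a phenyl group, and the allenolate adds to the si face, which gives R. The step needs bromide addition only at C4 and E alkene geometry; the ketal makes the ester the sole acceptor, and the aldehyde reaches the α-carbon in the plane of the C4 substituents from the bromine side, away from the bulky dioxolanyl group, which leaves ester and ketal cis. The dioxolane should survive because ionisation next to the electron-poor alkyne is disfavoured at these temperatures.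

**Step 4**
Reactants: 9 methyl (E)-3-bromo-3-(2-methyl-1,3-dioxolan-2-yl)-2-[(R)-1-(trimethylsilyloxy)butyl]prop-2-enoate
Product: 11 4-bromo-5-hydroxy-3-[(1R)-1-hydroxybutyl]-5-methylfuran-2(5H)-one, via keto ester 10 (not isolated)
Conditions: 2 M H2SO4, 1,4-dioxane, 50 °C
Reagents that add atoms: water, O
Why: Acid hydrolysis removes the silyl ether and the dioxolane, and the freed ketone, held cis to the ester on the tetrasubstituted alkene, closes through its hydrate onto the ester with loss of methanol to give the cyclic pseudo-acid (ring–chain tautomerism of cis-4-oxo-2-enoic acids); the C1' carbinol sits on an electron-poor alkene and should not ionise, and the sulfate counter-ion avoids halide exchange at C4.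

**Step 5**
Reactants: 11 4-bromo-5-hydroxy-3-[(1R)-1-hydroxybutyl]-5-methylfuran-2(5H)-one
Product: 13 (1R)-1-(4-bromo-5-methylidene-2-oxo-2,5-dihydrofuran-3-yl)butyl acetate, via diacetate 12 (not isolated)
Conditions: Ac2O, H2SO4 (cat.), 20 → 50 °C
Reagents that add atoms: acetic anhydride, CC(=O)OC(C)=O
Why: Acid-catalysed acetylation of both hydroxyls followed by E1 loss of acetic acid from the tertiary 5-acetoxy pseudo-ester (the classical acetic anhydride/sulfuric acid enol-lactonisation of acetylacrylic-type lactols) forms the exocyclic methylene and masks the C1' hydroxyl, which is acylated at oxygen and so keeps its configuration.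

**Step 6**
Reactants: 13 (1R)-1-(4-bromo-5-methylidene-2-oxo-2,5-dihydrofuran-3-yl)butyl acetate
Product: 15 (1R)-1-[(5Z)-4-bromo-5-(iodomethylidene)-2-oxo-2,5-dihydrofuran-3-yl]butyl acetate, via chloroiodide adduct 14 (not isolated)
Conditions: ICl, CH2Cl2, −20 °C, dark; then i-Pr2NEt, −20 → 0 °C
Reagents that add atoms: iodine monochloride, ClI
Why: Electrophilic iodination of the enol-ester alkene places iodine on C6 and chloride on the oxygen-stabilised C5, and base-induced dehydrochlorination (the halogen addition/dehydrohalogenation sequence used for 5-halomethylidene furanones) gives the iodoalkene, with Z favoured because iodine avoids the C4 bromine.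

**Step 7**
Reactants: 15 (1R)-1-[(5Z)-4-bromo-5-(iodomethylidene)-2-oxo-2,5-dihydrofuran-3-yl]butyl acetate
Product: 16 (5Z)-4-bromo-3-[(1R)-1-hydroxybutyl]-5-(iodomethylidene)furan-2(5H)-one
Conditions: 4-MeC6H4SO3H·H2O (cat.), MeOH, 40 °C, dark
Reagents that add atoms: none
Why: Acid-catalysed transesterification cleaves the acetate by acyl–oxygen fission, so C1' keeps its R configuration, and the base-sensitive halogenated ylidene butenolide is never exposed to a nucleophilic base.

**Compound list**

1 | but-3-yn-2-one | CC(=O)C#C | starting material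
2 | 2-ethynyl-2-methyl-1,3-dioxolane | C#CC1(C)OCCO1 | intermediate
3 | methyl chloroformate | COC(=O)Cl | starting material
4 | lithium (2-methyl-1,3-dioxolan-2-yl)acetylide, formed in the flask | [Li]C#CC1(C)OCCO1 | intermediate
5 | methyl 3-(2-methyl-1,3-dioxolan-2-yl)prop-2-ynoate | COC(=O)C#CC1(C)OCCO1 | intermediate
6 | butanal | CCCC=O | starting material
7 | bromotrimethylsilane | C[Si](C)(C)Br | starting material
8 | methyl trimethylsilyl allenyl ketene acetal with Br and the dioxolanyl group on the allene terminus, formed in the flask | COC(O[Si](C)(C)C)=C=C(Br)C1(C)OCCO1 | intermediate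
9 | methyl (E)-3-bromo-3-(2-methyl-1,3-dioxolan-2-yl)-2-[(R)-1-(trimethylsilyloxy)butyl]prop-2-enoate (ester and ketal cis) | CCC[C@@H](O[Si](C)(C)C)/C(C(=O)OC)=C(\Br)C1(C)OCCO1 | intermediate
10 | methyl (E)-3-bromo-2-[(R)-1-hydroxybutyl]-4-oxopent-2-enoate (ester and acetyl cis), formed in the flask | CCC[C@@H](O)/C(C(=O)OC)=C(\Br)C(C)=O | intermediate
11 | 4-bromo-5-hydroxy-3-[(1R)-1-hydroxybutyl]-5-methylfuran-2(5H)-one (both C5 epimers) | CCC[C@@H](O)C1=C(Br)C(C)(O)OC1=O | intermediate
12 | (1R)-1-(5-acetoxy-4-bromo-5-methyl-2-oxo-2,5-dihydrofuran-3-yl)butyl acetate (both C5 epimers), formed in the flask | CCC[C@@H](OC(C)=O)C1=C(Br)C(C)(OC(C)=O)OC1=O | intermediate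
13 | (1R)-1-(4-bromo-5-methylidene-2-oxo-2,5-dihydrofuran-3-yl)butyl acetate | CCC[C@@H](OC(C)=O)C1=C(Br)C(=C)OC1=O | intermediate
14 | (1R)-1-[4-bromo-5-chloro-5-(iodomethyl)-2-oxo-2,5-dihydrofuran-3-yl]butyl acetate (both C5 epimers), formed in the flask | CCC[C@@H](OC(C)=O)C1=C(Br)C(Cl)(CI)OC1=O | intermediate
15 | (1R)-1-[(5Z)-4-bromo-5-(iodomethylidene)-2-oxo-2,5-dihydrofuran-3-yl]butyl acetate | CCC[C@@H](OC(C)=O)C1=C(Br)/C(=C/I)OC1=O | intermediate
16 | (5Z)-4-bromo-3-[(1R)-1-hydroxybutyl]-5-(iodomethylidene)furan-2(5H)-one | CCC[C@@H](O)C1=C(Br)/C(=C/I)OC1=O | target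

**Totals**

Total step count: 7. Longest linear sequence: 7 steps (1 → 16).

**Steps most likely to fail**

Step 3 (the proposed new method). Bromide may add too slowly to the internal ynoate at a temperature the dioxolane tolerates. The aldehyde may also take the allenolate from the ketal side, which would put ester and ketal trans, or facial selectivity at butanal may be poor. The fallback uses only known reaction types, sets out from 2 and returns at 11.
- Lithiated 2 is acylated with N-methoxy-N-methylbutanamide to give 1-(2-methyl-1,3-dioxolan-2-yl)hex-1-yn-3-one F1.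
- Noyori transfer hydrogenation of this alkynyl ketone with RuCl[(R,R)-TsDPEN](p-cymene) in i-PrOH should give (3R)-1-(2-methyl-1,3-dioxolan-2-yl)hex-1-yn-3-ol F2.
- Hydroxyl-directed anti-carbomagnesiation with vinylmagnesium chloride places vinyl on the carbinol-side alkyne carbon and magnesium on the far carbon, held cis to C1' by the alkoxide chelate. An N-bromosuccinimide quench then gives (3R,1Z)-1-bromo-2-ethenyl-1-(2-methyl-1,3-dioxolan-2-yl)hex-1-en-3-ol F3, with Br beside C1' and vinyl beside the ketal.
- Lemieux–Johnson cleavage of the terminal vinyl group (OsO4 cat., NaIO4, 2,6-lutidine) gives (2E)-3-bromo-2-[(1R)-1-hydroxybutyl]-3-(2-methyl-1,3-dioxolan-2-yl)prop-2-enal F4.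
- Pinnick oxidation (NaClO2, NaH2PO4, 2-methylbut-2-ene) gives (2E)-3-bromo-2-[(1R)-1-hydroxybutyl]-3-(2-methyl-1,3-dioxolan-2-yl)prop-2-enoic acid F5.
- Aqueous H2SO4 in dioxane removes the ketal and closes the acid onto the ketone to give lactol 11.

Step 6. Iodine monochloride addition may revert when base is added, the amine may attack the halogenated butenolide, or the elimination may give a poor Z/E ratio. The fallback sets out from 13 and returns at 15. The alkene is hydroxy-iodinated with N-iodosuccinimide in wet MeCN to give (1R)-1-[4-bromo-5-hydroxy-5-(iodomethyl)-2-oxo-2,5-dihydrofuran-3-yl]butyl acetate F6. This lactol is then dehydrated with P2O5 in CH2Cl2, without base and under conditions that let the alkene settle to the more stable Z geometry.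

Step 5. Loss of acetic acid from the 5-acetoxy intermediate may stall, or the hot acidic anhydride may cause elimination or ionisation at C1'. The fallback sets out from 9 and returns at 13, and protects C1' before any lactol exists.
- Cold dilute HCl in THF removes only the silyl group to give methyl (E)-3-bromo-2-[(R)-1-hydroxybutyl]-3-(2-methyl-1,3-dioxolan-2-yl)prop-2-enoate F7.
- Ac2O/pyridine with catalytic 4-(dimethylamino)pyridine at 0 °C gives methyl (E)-2-[(R)-1-acetoxybutyl]-3-bromo-3-(2-methyl-1,3-dioxolan-2-yl)prop-2-enoate F8.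
- CF3CO2H/H2O gives (1R)-1-(4-bromo-5-hydroxy-5-methyl-2-oxo-2,5-dihydrofuran-3-yl)butyl acetate F9.
- P2O5 in refluxing CH2Cl2 dehydrates only the tertiary lactol to give 13.

**Further compounds**

F1 | step 3 | 1-(2-methyl-1,3-dioxolan-2-yl)hex-1-yn-3-one | CCCC(=O)C#CC1(C)OCCO1
F2 | step 3 | (3R)-1-(2-methyl-1,3-dioxolan-2-yl)hex-1-yn-3-ol | CCC[C@@H](O)C#CC1(C)OCCO1
F3 | step 3 | (3R,1Z)-1-bromo-2-ethenyl-1-(2-methyl-1,3-dioxolan-2-yl)hex-1-en-3-ol | CCC[C@@H](O)/C(C=C)=C(\Br)C1(C)OCCO1
F4 | step 3 | (2E)-3-bromo-2-[(1R)-1-hydroxybutyl]-3-(2-methyl-1,3-dioxolan-2-yl)prop-2-enal | CCC[C@@H](O)/C(C=O)=C(\Br)C1(C)OCCO1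
F5 | step 3 | (2E)-3-bromo-2-[(1R)-1-hydroxybutyl]-3-(2-methyl-1,3-dioxolan-2-yl)prop-2-enoic acid | CCC[C@@H](O)/C(C(=O)O)=C(\Br)C1(C)OCCO1
F6 | step 6 | (1R)-1-[4-bromo-5-hydroxy-5-(iodomethyl)-2-oxo-2,5-dihydrofuran-3-yl]butyl acetate | CCC[C@@H](OC(C)=O)C1=C(Br)C(O)(CI)OC1=O
F7 | step 5 | methyl (E)-3-bromo-2-[(R)-1-hydroxybutyl]-3-(2-methyl-1,3-dioxolan-2-yl)prop-2-enoate | CCC[C@@H](O)/C(C(=O)OC)=C(\Br)C1(C)OCCO1
F8 | step 5 | methyl (E)-2-[(R)-1-acetoxybutyl]-3-bromo-3-(2-methyl-1,3-dioxolan-2-yl)prop-2-enoate | CCC[C@@H](OC(C)=O)/C(C(=O)OC)=C(\Br)C1(C)OCCO1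
F9 | step 5 | (1R)-1-(4-bromo-5-hydroxy-5-methyl-2-oxo-2,5-dihydrofuran-3-yl)butyl acetate | CCC[C@@H](OC(C)=O)C1=C(Br)C(C)(O)OC1=O
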